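**Retrosynthetic overview**

1. Ring atoms are numbered C1 (heptenyl), C2 and C6 (carboxamides), C3 (pentyl), C4=C5 (alkene). The strategy rests on this single cyclohexene ring, in which the C3 pentyl group is allylic to C4=C5. Moving the alkene to C3=C4 and placing an oxygen leaving group on C5, cis to the C2 and C6 carbonyls, reveals a Diels–Alder retron across C1–C2 and C5–C6.
2. Target 18 ⇐ phosphine-directed syn-SN2' delivery of pentyl to C3 of the C5 o-(diphenylphosphanyl)benzoate 16 ⇐ C5 alcohol bis(isobutylamide) 15 ⇐ hydroxy imide ester 12.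
3. 12 ⇐ cycloadduct 10 ⇐ [4+2] of the 2,3-alkene of dienoyl oxazolidinone 4 (ring C6 and C1) with acyloxy dienoate 9 (ring C2 to C5). This step forms the only ring.
4. 4 ⇐ (2E,4E)-deca-2,4-dienoic acid 1 + auxiliary 2. 9 ⇐ glutaconaldehyde enolate 6 (from pyridine–SO3, 5) by O-acylation, oxidation and esterification.

Key step: step 6

Remark on the chemistry: adduct 10 holds a β-acyloxy imide and a vinylogous β-acyloxy ester, so basic deacylation would eliminate the C5 oxygen. The acyloxy donor is therefore a 2,2,2-trichloroethyl carbonate (removed by zinc in acid), and both carboxamides are made while C5 is still a free alcohol. Compounds 5, 13, 17 and 2-(diphenylphosphanyl)benzoic acid are taken as bought.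

**Route**

Step 1
Reactants: 1 (2E,4E)-deca-2,4-dienoic acid; 2 (4S)-4-benzyl-1,3-oxazolidin-2-one
Product: 4 (4S)-4-benzyl-3-[(2E,4E)-deca-2,4-dienoyl]-1,3-oxazolidin-2-one, via pivalic mixed anhydride 3 (not isolated)
Conditions: t-BuCOCl, Et3N, THF, −20 °C; then 2, LiCl, −20 °C → rt
Reagents that add atoms: none
Why: Mixed-anhydride N-acylation with LiCl/Et3N transfers the dienoyl group to the oxazolidinone nitrogen without a strong base that could deconjugate the diene; no stereocenter is formed.

Step 2
Reactants: 5 pyridine–sulfur trioxide complex (pyridinium-1-sulfonate)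
Product: 6 potassium (1E,3E)-5-oxopenta-1,3-dien-1-olate (glutaconaldehyde potassium enolate)
Conditions: KOH, H2O, −20 → 40 °C
Reagents that add atoms: potassium hydroxide, [K+].[OH-]
Why: Hydroxide adds to C2 of the N-sulfonated pyridinium ring, the dihydropyridine opens and the N-sulfonyl imine is hydrolysed (Zincke-type ring opening), which should give the all-trans five-carbon enolate.

Step 3
Reactants: 6 glutaconaldehyde potassium enolate
Product: 7 (1E,3E)-5-oxopenta-1,3-dien-1-yl 2,2,2-trichloroethyl carbonate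
Conditions: Cl3CCH2OCOCl, CH2Cl2, 0 °C → rt
Reagents that add atoms: 2,2,2-trichloroethyl chloroformate, ClC(=O)OCC(Cl)(Cl)Cl
Why: The hard chloroformate should acylate the delocalised enolate at oxygen (O-acylation, as acid chlorides do), and the all-trans anion gives the (E,E)-dienyl carbonate.

Step 4
Reactants: 7 dienal carbonate
Product: 8 (2E,4E)-5-{[(2,2,2-trichloroethoxy)carbonyl]oxy}penta-2,4-dienoic acid
Conditions: NaClO2, NaH2PO4, 2-methyl-2-butene, t-BuOH–H2O, 0 °C → rt
Reagents that add atoms: sodium chlorite, [Na+].[O-]Cl=O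
Why: Pinnick oxidation converts the enal to the acid under buffered, weakly acidic conditions that leave the enol carbonate and both E-alkenes untouched.

Step 5
Reactants: 8 dienoic acid
Product: 9 methyl (2E,4E)-5-{[(2,2,2-trichloroethoxy)carbonyl]oxy}penta-2,4-dienoate
Conditions: Me3SiCHN2, PhMe–MeOH, 0 °C
Reagents that add atoms: (trimethylsilyl)diazomethane, C[Si](C)(C)C=[N+]=[N-]
Why: Methyl ester formation with Me3SiCHN2 needs no base or acid, so the base-labile enol carbonate should survive.

Step 6
Reactants: 4 dienoyl oxazolidinone; 9 acyloxy dienoate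
Product: 10 methyl (1R,4S,5R,6R)-5-{[(4S)-4-benzyl-2-oxo-1,3-oxazolidin-3-yl]carbonyl}-6-[(1E)-hept-1-en-1-yl]-4-{[(2,2,2-trichloroethoxy)carbonyl]oxy}cyclohex-2-ene-1-carboxylate (overview numbering: C2 ester, C5 carbonate and C6 imide on one face, C1 heptenyl on the other, alkene C3=C4)
Conditions: Me2AlCl (1.4 equiv), 9 (2.5 equiv), CH2Cl2, −30 → 0 °C; aq. HCl work-up
Reagents that add atoms: none
Why: Me2AlCl should turn 4 into the cationic Me2Al chelate of both imide carbonyls, which holds the enoyl unit s-cis and makes its 2,3-alkene the 2π partner of a concerted, asynchronous normal-demand Diels–Alder reaction; the closest known reaction type is the dialkylaluminium chloride-promoted cycloaddition of N-enoyl oxazolidinones, combined with the ortho- and endo-selective additions of 1-acyloxybutadienes. The cyclohexene closes in one suprafacial [4+2] event that forms C1–C2 and C5–C6. C1 and C6 are controlled by the auxiliary: the benzyl group covers one face of the planar chelate, the diene adds to the other (the Si face at the α-carbon), and the E-alkene fixes their trans relation. C2 and C5 follow from the E,E-diene (ester and carbonate cis) and from the endo position of the chelated carbonyl (both cis to the C6 acyl group). Regiochemistry is secured by the carbonate oxygen, which makes the ester-bearing diene terminus the nucleophilic end that bonds to the β-carbon, and site selectivity for the 2,3- over the 4,5-alkene by the directly bound chelated carbonyl. The step needs reactivity above all, because the diene is weakened by its ester; 1.4 equiv of Lewis acid leaves almost no free Me2AlCl to complex the dienoate, and excess diene with warming to 0 °C should drive conversion.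

Step 7
Reactants: 10 cycloadduct
Product: 12 methyl (1R,4S,5R,6R)-5-{[(4S)-4-benzyl-2-oxo-1,3-oxazolidin-3-yl]carbonyl}-6-[(1E)-hept-1-en-1-yl]-4-hydroxycyclohex-2-ene-1-carboxylate, via C5 hydrogen carbonate 11 (not isolated)
Conditions: Zn dust, AcOH–THF, rt
Reagents that add atoms: none
Why: Zinc reduces the trichloroethyl group with loss of chloride and 1,1-dichloroethene (reductive β-elimination) and the hydrogen carbonate loses CO2; in the acidic medium neither elimination of the C5 oxygen nor enolisation at C2 or C6 should occur, so all four stereocenters are kept.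

Step 8
Reactants: 12 hydroxy imide ester; 13 2-methylpropan-1-amine (isobutylamine)
Product: 15 (1R,2S,3R,6S)-2-[(1E)-hept-1-en-1-yl]-6-hydroxy-N1,N3-bis(2-methylpropyl)cyclohex-4-ene-1,3-dicarboxamide, via C6 monoamide methyl ester 14 (not isolated)
Conditions: 13 (8 equiv), AlMe3 (6 equiv), CH2Cl2, 0 °C; then 12, 0 → 40 °C; aq. HCl work-up
Reagents that add atoms: none
Why: Weinreb-type aminolysis with Me2AlNH-i-Bu, in which the C5 aluminium alkoxide guides the reagent to the exocyclic imide carbonyl (as with aldol adducts) and the less hindered C2 methyl ester then follows; the alkoxide is no leaving group and the reagent is weakly basic, so C2, C5 and C6 should keep their configuration.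

Step 9
Reactants: 15 hydroxy bis(isobutylamide)
Product: 16 (1S,4R,5S,6R)-5-[(1E)-hept-1-en-1-yl]-4,6-bis[(2-methylpropyl)carbamoyl]cyclohex-2-en-1-yl 2-(diphenylphosphanyl)benzoate
Conditions: 2-(Ph2P)C6H4CO2H, DCC, DMAP, CH2Cl2, rt, under argon
Reagents that add atoms: 2-(diphenylphosphanyl)benzoic acid, OC(=O)c1ccccc1P(c1ccccc1)c1ccccc1
Why: Steglich esterification acylates the C5 oxygen without touching the C5–O bond (retention), and the α-hydrogens of secondary amides are too weakly acidic for DMAP to trigger elimination of the new ester.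

Step 10
Reactants: 16 allylic o-(diphenylphosphanyl)benzoate; 17 pentylmagnesium bromide
Product: 18 (1R,2R,3S,6R)-2-[(1E)-hept-1-en-1-yl]-N1,N3-bis(2-methylpropyl)-6-pentylcyclohex-4-ene-1,3-dicarboxamide (target)
Conditions: 17 (2.0 equiv), Et2O–CH2Cl2, −20 °C; then CuBr·SMe2 (0.5 equiv), 17 (1.3 equiv, slow addition), rt
Reagents that add atoms: none
Why: Directed copper-mediated allylic substitution (syn-SN2'): the first two equivalents of 17 convert both amide NH groups into magnesium amidates (which also blocks α-deprotonation), then the phosphine binds the pentylcopper species (monovalent copper) and delivers it to C3 on the face from which the C5 ester leaves, via a trivalent copper allyl intermediate and reductive elimination, so pentyl ends up cis to the C2 and C6 carboxamides and the alkene moves to C4=C5.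

**Compound list**

1 | (2E,4E)-deca-2,4-dienoic acid | CCCCC/C=C/C=C/C(=O)O | starting material
2 | (4S)-4-benzyl-1,3-oxazolidin-2-one | O=C1N[C@@H](Cc2ccccc2)CO1 | starting material
3 | (2E,4E)-deca-2,4-dienoic pivalic anhydride | CCCCC/C=C/C=C/C(=O)OC(=O)C(C)(C)C | intermediate
4 | (4S)-4-benzyl-3-[(2E,4E)-deca-2,4-dienoyl]-1,3-oxazolidin-2-one | CCCCC/C=C/C=C/C(=O)N1[C@@H](Cc2ccccc2)COC1=O | intermediate
5 | pyridine–sulfur trioxide complex (pyridinium-1-sulfonate) | [O-]S(=O)(=O)[n+]1ccccc1 | starting material
6 | potassium (1E,3E)-5-oxopenta-1,3-dien-1-olate | [K+].[O-]/C=C/C=C/C=O | intermediate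
7 | (1E,3E)-5-oxopenta-1,3-dien-1-yl 2,2,2-trichloroethyl carbonate | O=C/C=C/C=C/OC(=O)OCC(Cl)(Cl)Cl | intermediate
8 | (2E,4E)-5-{[(2,2,2-trichloroethoxy)carbonyl]oxy}penta-2,4-dienoic acid | OC(=O)/C=C/C=C/OC(=O)OCC(Cl)(Cl)Cl | intermediate
9 | methyl (2E,4E)-5-{[(2,2,2-trichloroethoxy)carbonyl]oxy}penta-2,4-dienoate | COC(=O)/C=C/C=C/OC(=O)OCC(Cl)(Cl)Cl | intermediate
10 | methyl (1R,4S,5R,6R)-5-{[(4S)-4-benzyl-2-oxo-1,3-oxazolidin-3-yl]carbonyl}-6-[(1E)-hept-1-en-1-yl]-4-{[(2,2,2-trichloroethoxy)carbonyl]oxy}cyclohex-2-ene-1-carboxylate | CCCCC/C=C/[C@H]1[C@H](C(=O)OC)C=C[C@H](OC(=O)OCC(Cl)(Cl)Cl)[C@@H]1C(=O)N2[C@@H](Cc3ccccc3)COC2=O | intermediate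
11 | methyl (1R,4S,5R,6R)-5-{[(4S)-4-benzyl-2-oxo-1,3-oxazolidin-3-yl]carbonyl}-4-(carboxyoxy)-6-[(1E)-hept-1-en-1-yl]cyclohex-2-ene-1-carboxylate | CCCCC/C=C/[C@H]1[C@H](C(=O)OC)C=C[C@H](OC(=O)O)[C@@H]1C(=O)N2[C@@H](Cc3ccccc3)COC2=O | intermediate
12 | methyl (1R,4S,5R,6R)-5-{[(4S)-4-benzyl-2-oxo-1,3-oxazolidin-3-yl]carbonyl}-6-[(1E)-hept-1-en-1-yl]-4-hydroxycyclohex-2-ene-1-carboxylate | CCCCC/C=C/[C@H]1[C@H](C(=O)OC)C=C[C@H](O)[C@@H]1C(=O)N2[C@@H](Cc3ccccc3)COC2=O | intermediate
13 | 2-methylpropan-1-amine (isobutylamine) | CC(C)CN | starting material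
14 | methyl (1R,4S,5R,6R)-6-[(1E)-hept-1-en-1-yl]-4-hydroxy-5-[(2-methylpropyl)carbamoyl]cyclohex-2-ene-1-carboxylate | CCCCC/C=C/[C@H]1[C@H](C(=O)OC)C=C[C@H](O)[C@@H]1C(=O)NCC(C)C | intermediate
15 | (1R,2S,3R,6S)-2-[(1E)-hept-1-en-1-yl]-6-hydroxy-N1,N3-bis(2-methylpropyl)cyclohex-4-ene-1,3-dicarboxamide | CCCCC/C=C/[C@H]1[C@H](C(=O)NCC(C)C)C=C[C@H](O)[C@@H]1C(=O)NCC(C)C | intermediate
16 | (1S,4R,5S,6R)-5-[(1E)-hept-1-en-1-yl]-4,6-bis[(2-methylpropyl)carbamoyl]cyclohex-2-en-1-yl 2-(diphenylphosphanyl)benzoate | CCCCC/C=C/[C@H]1[C@H](C(=O)NCC(C)C)C=C[C@H](OC(=O)c2ccccc2P(c3ccccc3)c4ccccc4)[C@@H]1C(=O)NCC(C)C | intermediate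
17 | pentylmagnesium bromide | CCCCC[Mg]Br | starting material
18 | (1R,2R,3S,6R)-2-[(1E)-hept-1-en-1-yl]-N1,N3-bis(2-methylpropyl)-6-pentylcyclohex-4-ene-1,3-dicarboxamide | CCCCC/C=C/[C@H]1[C@H](C(=O)NCC(C)C)[C@H](CCCCC)C=C[C@@H]1C(=O)NCC(C)C | target

**Step count**

Total: 10 steps. Longest linear sequence: 9 steps (steps 2 to 10, from 5 to 18).

**Steps most likely to fail**

1. Step 6. The cycloaddition may be too slow. The diene is weakened by its ester and the β-alkenyl imide is a sluggish dienophile toward open-chain dienes, so Lewis-acid-induced breakdown of the enol carbonate or oligomerisation of the dienoyl imide may outrun the [4+2]; forcing conditions would also erode site and facial control. The fallback puts a stronger donor on the diene and sets out from 6. O-Silylation (i-Pr3SiCl, THF, 0 °C) should give (2E,4E)-5-[(triisopropylsilyl)oxy]penta-2,4-dienal F1. Pinnick oxidation gives (2E,4E)-5-[(triisopropylsilyl)oxy]penta-2,4-dienoic acid F2, and Me3SiCHN2 gives methyl (2E,4E)-5-[(triisopropylsilyl)oxy]penta-2,4-dienoate F3. This silyl dienol ether is more nucleophilic at its ester-bearing terminus and should add to the Me2AlCl chelate of 4 at −78 → −40 °C (Mukaiyama–Michael-type bonding at C1–C2, then closure at C5–C6) to give the C5 triisopropylsilyl ether of 12 F4. HF·pyridine in THF frees the alcohol, and the route is rejoined at 12.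

2. Step 10. The intramolecular delivery may fail on the bis-magnesium amidate through aggregation or loss of the phosphine–copper contact, leading to substitution at C5 without transposition, entry of pentyl from the wrong face, or elimination to a cyclohexadiene. The fallback sets out from 15 and replaces directed syn attack by inversion followed by the normal anti attack. Mitsunobu reaction with picolinic acid (PPh3, DIAD, THF, 0 °C) should invert C5 and give the C5-epimeric (1R,4R,5S,6R)-5-[(1E)-hept-1-en-1-yl]-4,6-bis[(2-methylpropyl)carbamoyl]cyclohex-2-en-1-yl pyridine-2-carboxylate F5. Copper-mediated anti-SN2' substitution with 17 (3.3 equiv, CuBr·SMe2, THF, −40 → 0 °C) then places pentyl on C3 opposite the leaving group, which is the face of the two carboxamides, and arrives at 18.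

3. Step 8. The aminolysis may go astray by attack at the ring carbonyl of the auxiliary, by incomplete conversion of the C2 ester, or by epimerisation at C2 on prolonged heating. The fallback sets out from 12 and separates cleavage from amide formation. LiOH/H2O2 (THF–H2O, 0 °C) removes the auxiliary by hydroperoxide attack at the exocyclic carbonyl and should give the C6 carboxylic acid with the C2 methyl ester and C5 alcohol kept F6. Me3SnOH (1,2-dichloroethane, 80 °C) cleaves the methyl ester without a base strong enough to move the C3=C4 alkene into conjugation and gives the C5-hydroxy C2,C6-dicarboxylic acid F7. Coupling with 13 (EDC·HCl, HOBt, i-Pr2NEt, DMF, rt) returns to 15.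

**Further compounds**

F1 | step 6 | (2E,4E)-5-[(triisopropylsilyl)oxy]penta-2,4-dienal | O=C/C=C/C=C/O[Si](C(C)C)(C(C)C)C(C)C
F2 | step 6 | (2E,4E)-5-[(triisopropylsilyl)oxy]penta-2,4-dienoic acid | OC(=O)/C=C/C=C/O[Si](C(C)C)(C(C)C)C(C)C
F3 | step 6 | methyl (2E,4E)-5-[(triisopropylsilyl)oxy]penta-2,4-dienoate | COC(=O)/C=C/C=C/O[Si](C(C)C)(C(C)C)C(C)C
F4 | step 6 | C5 triisopropylsilyl ether of 12 (ring configuration as in 12) | CCCCC/C=C/[C@H]1[C@H](C(=O)OC)C=C[C@H](O[Si](C(C)C)(C(C)C)C(C)C)[C@@H]1C(=O)N2[C@@H](Cc3ccccc3)COC2=O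
F5 | step 10 | (1R,4R,5S,6R)-5-[(1E)-hept-1-en-1-yl]-4,6-bis[(2-methylpropyl)carbamoyl]cyclohex-2-en-1-yl pyridine-2-carboxylate (C5 epimer) | CCCCC/C=C/[C@H]1[C@H](C(=O)NCC(C)C)C=C[C@@H](OC(=O)c2ccccn2)[C@@H]1C(=O)NCC(C)C
F6 | step 8 | 6-[(1E)-hept-1-en-1-yl]-2-hydroxy-5-(methoxycarbonyl)cyclohex-3-ene-1-carboxylic acid (ring configuration as in 12) | CCCCC/C=C/[C@H]1[C@H](C(=O)OC)C=C[C@H](O)[C@@H]1C(=O)O
F7 | step 8 | 2-[(1E)-hept-1-en-1-yl]-6-hydroxycyclohex-4-ene-1,3-dicarboxylic acid (ring configuration as in 15) | CCCCC/C=C/[C@H]1[C@H](C(=O)O)C=C[C@H](O)[C@@H]1C(=O)O
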